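The upper pyran ring C is disconnected at O1–C2 and C4–C4a. Both bonds flank benzo ring A, which is simply resorcinol acting as a C,O-1,3-dinucleophile; C4 is doubly benzylic (ring A and the phloroglucinol-type benzo ring D of the lower unit) and C2 is benzylic to aryl ring B, so C2–C3–C4 is a latent 1,3-dielectrophile. In one operation a chiral Brønsted acid joins resorcinol to a chalcone built on C8 of benzyl-protected (−)-epiafzelechin: Friedel–Crafts conjugate addition sets C4, and hemiketalisation with dehydration closes ring C as a 4H-chromene. Face-selective hydrogenation then sets C2 cis and frees all hydroxyls.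

Key step: step 5

Assumption 1: (−)-epiafzelechin is bought as the isolated natural product (catalogue reference compound) and supplies both stereocentres of the lower unit.
Assumption 2: the (R)-antipode of the acid catalyst is written in step 5 and stands for whichever antipode delivers the 4S adduct; the sense of induction has to be established in the first run.

Step 1
Reactants: 1 (−)-epiafzelechin
Product: 2 (2R,3R)-5,7-bis(benzyloxy)-2-[4-(benzyloxy)phenyl]-3,4-dihydro-2H-chromen-3-ol
Conditions: BnBr (3.3 equiv), K2CO3 (3.5 equiv), DMF, 0 °C → rt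
Reagents that add atoms: benzyl bromide, BrCc1ccccc1
Why: Williamson ether synthesis in which K2CO3 deprotonates only the three phenols, so the secondary 3-OH stays free and neither stereocentre is touched.

Step 2
Reactants: 2 tri-O-benzyl ether
Product: 3 (2R,3R)-3,5,7-tris(benzyloxy)-2-[4-(benzyloxy)phenyl]-3,4-dihydro-2H-chromene
Conditions: NaH (1.5 equiv), BnBr (1.3 equiv), DMF, 0 °C → rt
Reagents that add atoms: benzyl bromide, BrCc1ccccc1
Why: Williamson ether synthesis on the sodium alkoxide of the 3-OH; with O4' already benzylated the base cannot open the pyran ring through a quinone methide, so C2 and C3 should keep their configuration.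

Step 3
Reactants: 3 tetra-O-benzyl ether
Product: 5 (2R,3R)-3,5,7-tris(benzyloxy)-2-[4-(benzyloxy)phenyl]-3,4-dihydro-2H-chromene-8-carbaldehyde, via iminium chloride 4 (not isolated)
Conditions: POCl3 (1.5 equiv), DMF, 0 → 60 °C; then ice-water, rt
Reagents that add atoms: N,N-dimethylformamide, CN(C)C=O; water, O
Why: Vilsmeier–Haack formylation of the trioxygenated ring D, expected at C8 (between the ring oxygen and one benzyloxy group) rather than at C6 (between two benzyloxy groups), followed by hydrolysis of the iminium salt.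

Step 4
Reactants: 5 8-carbaldehyde; 6 1-[4-(benzyloxy)phenyl]ethan-1-one
Product: 8 (E)-1-[4-(benzyloxy)phenyl]-3-{(2R,3R)-3,5,7-tris(benzyloxy)-2-[4-(benzyloxy)phenyl]-3,4-dihydro-2H-chromen-8-yl}prop-2-en-1-one, via aldol adduct 7 (not isolated)
Conditions: KOH (50% aq), EtOH/THF, rt
Reagents that add atoms: none
Why: Claisen–Schmidt condensation, in which the non-enolisable aldehyde accepts the methyl ketone enolate and E1cB loss of water gives the conjugated (E)-enone under thermodynamic control.

Step 5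
Reactants: 8 chalcone; 9 resorcinol (benzene-1,3-diol)
Product: 12 (2R,3R)-3,5,7-tris(benzyloxy)-2-[4-(benzyloxy)phenyl]-8-{(4S)-2-[4-(benzyloxy)phenyl]-7-hydroxy-4H-chromen-4-yl}-3,4-dihydro-2H-chromene, via Michael adduct 10 (not isolated), via hemiketal 11 (not isolated)
Conditions: 9 (3 equiv), (R)-3,3'-bis(2,4,6-triisopropylphenyl)-1,1'-binaphthyl-2,2'-diyl N-triflylphosphoramide (10 mol%), 4 Å molecular sieves, CH2Cl2, −20 °C → rt
Reagents that add atoms: none
Why: Proposed new method: the triflylphosphoramide protonates the enone oxygen of 8 to a hydroxyallyl cation delocalised into the 5,7,8a-trioxygenated ring D, while its conjugate base holds one resorcinol hydroxyl, so that the resorcinol carbon ortho to that hydroxyl and para to the other adds to the β-carbon inside the chiral pocket (Friedel–Crafts conjugate addition, C4–C4a). The ortho hydroxyl of adduct 10 then adds to the ketone (6-exo-trig hemiketalisation, O1–C2, closing pyran ring C), and acid-catalysed loss of water from 11, driven by the sieves and by conjugation with ring B, gives the 4H-chromene. The closest known reactions are the Brønsted-acid-mediated formal [3+3] annulation of phenols and naphthols with chalcones to 2,4-diaryl-4H-chromenes and the chiral-phosphoric-acid-catalysed Friedel–Crafts/cyclodehydration of naphthols with activated enones; new here is catalyst control with a simple dihydroxybenzene on a chalcone whose β-aryl group is 2,6-dioxygenated. C4 is the only new stereocentre and is set by the catalyst, which shields one face of the planar cation and delivers the hydrogen-bonded nucleophile to the other; the lower-unit stereocentres are remote and are not expected to override it. Regiochemistry is secured because only the β-carbon is electrophilic, because the two activated carbons of resorcinol are equivalent and each lies ortho to a hydroxyl that can close the ring, and because O7 of ring D is benzylated and cannot compete for C2; excess resorcinol should suppress a second alkylation of the product.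

Step 6
Reactants: 12 (4S)-4H-chromene
Product: 13 (2R,3R)-8-[(2S,4S)-7-hydroxy-2-(4-hydroxyphenyl)-3,4-dihydro-2H-chromen-4-yl]-2-(4-hydroxyphenyl)-3,4-dihydro-2H-chromene-3,5,7-triol
Conditions: H2 (1 atm), Pd(OH)2/C, EtOAc/MeOH 1:1, rt
Reagents that add atoms: none
Why: Catalytic hydrogenation adds hydrogen syn to the C2=C3 enol ether from the face of ring C opposite the pseudo-axial ring D at C4, so the new C2–H is trans and ring B cis to ring D (2S from 4S), while the same catalyst hydrogenolyses the five benzyl ethers.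

Compound list
1 | (−)-epiafzelechin, (2R,3R)-2-(4-hydroxyphenyl)-3,4-dihydro-2H-chromene-3,5,7-triol | Oc1cc(O)c2c(c1)O[C@H](c1ccc(O)cc1)[C@H](O)C2 | starting material
2 | (2R,3R)-5,7-bis(benzyloxy)-2-[4-(benzyloxy)phenyl]-3,4-dihydro-2H-chromen-3-ol | c1ccccc1COc1cc(OCc2ccccc2)c2c(c1)O[C@H](c1ccc(OCc3ccccc3)cc1)[C@H](O)C2 | intermediate
3 | (2R,3R)-3,5,7-tris(benzyloxy)-2-[4-(benzyloxy)phenyl]-3,4-dihydro-2H-chromene | c1ccccc1COc1cc(OCc2ccccc2)c2c(c1)O[C@H](c1ccc(OCc3ccccc3)cc1)[C@H](OCc1ccccc1)C2 | intermediate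
4 | N-{[(2R,3R)-3,5,7-tris(benzyloxy)-2-[4-(benzyloxy)phenyl]-3,4-dihydro-2H-chromen-8-yl]methylidene}-N-methylmethanaminium chloride (not isolated) | c1ccccc1COc1cc(OCc2ccccc2)c2c(c1C=[N+](C)C)O[C@H](c1ccc(OCc3ccccc3)cc1)[C@H](OCc1ccccc1)C2.[Cl-] | intermediate
5 | (2R,3R)-3,5,7-tris(benzyloxy)-2-[4-(benzyloxy)phenyl]-3,4-dihydro-2H-chromene-8-carbaldehyde | c1ccccc1COc1cc(OCc2ccccc2)c2c(c1C=O)O[C@H](c1ccc(OCc3ccccc3)cc1)[C@H](OCc1ccccc1)C2 | intermediate
6 | 1-[4-(benzyloxy)phenyl]ethan-1-one | CC(=O)c1ccc(OCc2ccccc2)cc1 | starting material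
7 | 1-[4-(benzyloxy)phenyl]-3-hydroxy-3-{(2R,3R)-3,5,7-tris(benzyloxy)-2-[4-(benzyloxy)phenyl]-3,4-dihydro-2H-chromen-8-yl}propan-1-one, both carbinol epimers (not isolated) | c1ccccc1COc1cc(OCc2ccccc2)c2c(c1C(O)CC(=O)c1ccc(OCc3ccccc3)cc1)O[C@H](c1ccc(OCc3ccccc3)cc1)[C@H](OCc1ccccc1)C2 | intermediate
8 | (E)-1-[4-(benzyloxy)phenyl]-3-{(2R,3R)-3,5,7-tris(benzyloxy)-2-[4-(benzyloxy)phenyl]-3,4-dihydro-2H-chromen-8-yl}prop-2-en-1-one | c1ccccc1COc1cc(OCc2ccccc2)c2c(c1/C=C/C(=O)c1ccc(OCc3ccccc3)cc1)O[C@H](c1ccc(OCc3ccccc3)cc1)[C@H](OCc1ccccc1)C2 | intermediate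
9 | resorcinol (benzene-1,3-diol) | Oc1cccc(O)c1 | starting material
10 | (3S)-1-[4-(benzyloxy)phenyl]-3-(2,4-dihydroxyphenyl)-3-{(2R,3R)-3,5,7-tris(benzyloxy)-2-[4-(benzyloxy)phenyl]-3,4-dihydro-2H-chromen-8-yl}propan-1-one (not isolated) | c1ccccc1COc1cc(OCc2ccccc2)c2c(c1[C@@H](CC(=O)c1ccc(OCc3ccccc3)cc1)c1ccc(O)cc1O)O[C@H](c1ccc(OCc3ccccc3)cc1)[C@H](OCc1ccccc1)C2 | intermediate
11 | (4S)-2-[4-(benzyloxy)phenyl]-4-{(2R,3R)-3,5,7-tris(benzyloxy)-2-[4-(benzyloxy)phenyl]-3,4-dihydro-2H-chromen-8-yl}-3,4-dihydro-2H-chromene-2,7-diol, both C2 epimers (not isolated) | c1ccccc1COc1cc(OCc2ccccc2)c2c(c1[C@H]4CC(O)(c5ccc(OCc6ccccc6)cc5)Oc5cc(O)ccc54)O[C@H](c1ccc(OCc3ccccc3)cc1)[C@H](OCc1ccccc1)C2 | intermediate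
12 | (2R,3R)-3,5,7-tris(benzyloxy)-2-[4-(benzyloxy)phenyl]-8-{(4S)-2-[4-(benzyloxy)phenyl]-7-hydroxy-4H-chromen-4-yl}-3,4-dihydro-2H-chromene | c1ccccc1COc1cc(OCc2ccccc2)c2c(c1[C@H]4C=C(c5ccc(OCc6ccccc6)cc5)Oc5cc(O)ccc54)O[C@H](c1ccc(OCc3ccccc3)cc1)[C@H](OCc1ccccc1)C2 | intermediate
13 | (2R,3R)-8-[(2S,4S)-7-hydroxy-2-(4-hydroxyphenyl)-3,4-dihydro-2H-chromen-4-yl]-2-(4-hydroxyphenyl)-3,4-dihydro-2H-chromene-3,5,7-triol | Oc1ccc([C@@H]2C[C@H](c3c(O)cc(O)c4c3O[C@H](c3ccc(O)cc3)[C@H](O)C4)c3ccc(O)cc3O2)cc1 | target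

Total step count: 6. Longest linear sequence: 6 steps (1 → 13).

Steps most likely to fail

Step 5 (key step, proposed new method). The chiral acid may discriminate the two faces of the β-carbon poorly, because the ion pair is loose or the chiral lower unit interferes. The conjugate addition to an enone deactivated by two electron-rich aryl groups may also be slow, letting a second alkylation of the product or acid ionisation of the benzylic ether bond in the lower pyran ring compete. The fallback sets out from 8 and 9 and separates bond formation from stereocontrol, using known reactions only. HBF4·OEt2 and chloranil in AcOH/CH2Cl2 at rt should bring about the same C4–C4a/O1–C2 annulation without stereocontrol, giving the 4H-chromene as a C4-epimer mixture F1 (not isolated), from which chloranil abstracts the C4 hydride to give the 2,4-diaryl-7-hydroxyflavylium tetrafluoroborate F2, which has no stereocentre in ring C. Washing with aqueous NaHCO3 should give the neutral quinonoidal anhydrobase F3. With 10 mol% 3,3'-bis(2,4,6-triisopropylphenyl)-1,1'-binaphthyl-2,2'-diyl hydrogen phosphate (the enantiomer that gives the 4S chromene) and Hantzsch ester in toluene, F3 is re-protonated to the benzopyrylium as a chiral phosphate ion pair and hydride is delivered to C4 (the known enantioselective 1,4-reduction of 2,4-diarylbenzopyrylium ions). This comes back to the route at 12.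

Step 6. Hydrogenolytic opening of the benzylic C2–O1 bonds of either pyran ring may set in under the conditions needed to cleave five benzyl ethers, and facial selectivity on the enol ether may be incomplete. Palladium-mediated migration of the double bond to C3=C4 should be harmless, since it relays the configuration C4 → C2 → C4 to the same cis product. The fallback sets out from 12 and replaces the metal surface by an ionic reduction. Et3SiH and CF3CO2H in CH2Cl2 at −40 °C protonate C3 to the 2-aryl oxocarbenium ion, and axial hydride delivery anti to the pseudo-equatorial C4 substituent should give the 2,4-cis chroman pentabenzyl ether F4. Metal-free debenzylation with BCl3 and pentamethylbenzene in CH2Cl2 at −78 °C then comes back to the route at 13.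

Step 3. The electrophile may attack C6 as well as C8, and HCl formed at 60 °C may cleave benzyl ethers. The fallback sets out from 3 and replaces electrophilic formylation by halogen–metal exchange. N-Bromosuccinimide in CH2Cl2 at −78 °C should brominate C8 selectively (a dependable reaction of 5,7-di-O-benzyl flavans) to give the 8-bromide F5. Bromine–lithium exchange with n-BuLi in THF at −78 °C gives the 8-lithio compound F6 (not isolated), and a DMF quench with aqueous work-up comes back to the route at 5.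

Further compounds
F1 | step 5 | (2R,3R)-3,5,7-tris(benzyloxy)-2-[4-(benzyloxy)phenyl]-8-{2-[4-(benzyloxy)phenyl]-7-hydroxy-4H-chromen-4-yl}-3,4-dihydro-2H-chromene, mixture of C4 epimers (not isolated) | c1ccccc1COc1cc(OCc2ccccc2)c2c(c1C4C=C(c5ccc(OCc6ccccc6)cc5)Oc5cc(O)ccc54)O[C@H](c1ccc(OCc3ccccc3)cc1)[C@H](OCc1ccccc1)C2
F2 | step 5 | 2-[4-(benzyloxy)phenyl]-7-hydroxy-4-{(2R,3R)-3,5,7-tris(benzyloxy)-2-[4-(benzyloxy)phenyl]-3,4-dihydro-2H-chromen-8-yl}chromenylium tetrafluoroborate | c1ccccc1COc1cc(OCc2ccccc2)c2c(c1-c4cc(-c5ccc(OCc6ccccc6)cc5)[o+]c5cc(O)ccc45)O[C@H](c1ccc(OCc3ccccc3)cc1)[C@H](OCc1ccccc1)C2.F[B-](F)(F)F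
F3 | step 5 | 2-[4-(benzyloxy)phenyl]-4-{(2R,3R)-3,5,7-tris(benzyloxy)-2-[4-(benzyloxy)phenyl]-3,4-dihydro-2H-chromen-8-yl}-7H-chromen-7-one (quinonoidal anhydrobase) | c1ccccc1COc1cc(OCc2ccccc2)c2c(c1C4=C5C=CC(=O)C=C5OC(c5ccc(OCc6ccccc6)cc5)=C4)O[C@H](c1ccc(OCc3ccccc3)cc1)[C@H](OCc1ccccc1)C2
F4 | step 6 | (2R,3R)-3,5,7-tris(benzyloxy)-2-[4-(benzyloxy)phenyl]-8-{(2S,4S)-2-[4-(benzyloxy)phenyl]-7-hydroxy-3,4-dihydro-2H-chromen-4-yl}-3,4-dihydro-2H-chromene | c1ccccc1COc1cc(OCc2ccccc2)c2c(c1[C@H]4C[C@@H](c5ccc(OCc6ccccc6)cc5)Oc5cc(O)ccc54)O[C@H](c1ccc(OCc3ccccc3)cc1)[C@H](OCc1ccccc1)C2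
F5 | step 3 | (2R,3R)-3,5,7-tris(benzyloxy)-2-[4-(benzyloxy)phenyl]-8-bromo-3,4-dihydro-2H-chromene | c1ccccc1COc1cc(OCc2ccccc2)c2c(c1Br)O[C@H](c1ccc(OCc3ccccc3)cc1)[C@H](OCc1ccccc1)C2
F6 | step 3 | [(2R,3R)-3,5,7-tris(benzyloxy)-2-[4-(benzyloxy)phenyl]-3,4-dihydro-2H-chromen-8-yl]lithium (not isolated) | c1ccccc1COc1cc(OCc2ccccc2)c2c(c1[Li])O[C@H](c1ccc(OCc3ccccc3)cc1)[C@H](OCc1ccccc1)C2
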